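**Plan**

1. Retrosynthetic cuts, in order: the C1 ester C–O bond; the two aldehydes and the C6‑OH/C7=C8 pair, taken back to a 6α,7α‑epoxy‑11,12‑diol; ring A at C3–C4 and C5–C10, which opens ring B as well and leaves an open‑chain trienone; C1–C2 and C5–C6 (two Grignard additions); finally the chain is traced back through C1=C6 to a temporary cyclohexene, the Diels–Alder adduct of diethyl fumarate.
2. Enabling feature: ring A carries oxygen on C1, and its C4–C5 edge (gem‑dimethyl carbon and ring‑fusion CH) lies next to the C6 oxygen of ring B. As a C1 silyl enol ether and a C6 ketone these turn C10=C1–C2=C3 into a 2‑silyloxy diene and C5=C4 into an enone dienophile, tied together by the four ring‑B carbons C6–C9.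
3. Forward: temporary ring (sets C8 and C9) → ozonolysis to the chain → diene at one end, enone at the other → one intramolecular Diels–Alder reaction closes rings A and B together and creates both quaternary carbons (C4, C10) → C6 ketone to the Δ6 alkene, C1 to the 1β‑ester, α‑epoxide, oxidation with β‑elimination.
4. Stereochemistry: C9 (and the relay centre C8) from a catalytic enantioselective cycloaddition; C10 and C5 in the key step under control of C9/C8 and the (Z)‑enol ether; C1 by axial hydride attack; C6 by α‑face epoxidation.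

Key step: step 11

Assumption: the (R)‑configured oxazaborolidinium catalyst of step 2 is taken to expose the dienophile face that leads to the (1R,2R)‑diester 4; should the facial sense be the reverse, its enantiomer is used and nothing else changes.

Remark: drimane numbering of the target is used for all carbons, also in the open‑chain compounds (C1–C10 decalin, C11 on C9, C12 on C8, two methyls on C4, one on C10). TIPS = triisopropylsilyl, TBS = tert‑butyldimethylsilyl. Where the methyl‑bearing carbon (future C10) or a carbinol carbon is formed as an epimer mixture before step 9, this is stated; these centres are erased in steps 8 and 9.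

**Route**

Step 1
Reactants: 1 (E)-pent-3-en-2-one
Product: 2 (E)-2-(triisopropylsilyloxy)penta-1,3-diene
Conditions: TIPSOTf, Et3N, CH2Cl2, 0 °C
Reagents that add atoms: triisopropylsilyl trifluoromethanesulfonate, CC(C)[Si](OS(=O)(=O)C(F)(F)F)(C(C)C)C(C)C
Why: soft enolisation of the enone at its α'-methyl group (silyl triflate/amine) should give the cross‑conjugated 2‑silyloxy diene with the (E) double bond untouched.

Step 2
Reactants: 2 (E)-2-(triisopropylsilyloxy)penta-1,3-diene; 3 diethyl fumarate
Product: 4 diethyl (1R,2R)-3-methyl-5-(triisopropylsilyloxy)cyclohex-4-ene-1,2-dicarboxylate (C3 epimers)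
Conditions: (R)-1-(2-methylphenyl)-3,3-diphenyltetrahydro-1H,3H-pyrrolo[1,2-c][1,3,2]oxazaborole·HN(SO2CF3)2 (10 mol %), CH2Cl2, −78 → −40 °C
Reagents that add atoms: none
Why: catalytic enantioselective Diels–Alder reaction of a 2‑silyloxy diene with a fumarate; the trans relation of the two ester carbons (future C8, C9) follows from the (E)-dienophile and their absolute configuration from face shielding by the chiral boron Lewis acid, while the ring itself is temporary.

Step 3
Reactants: 4 diethyl (1R,2R)-3-methyl-5-(triisopropylsilyloxy)cyclohex-4-ene-1,2-dicarboxylate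
Product: 5 [(1R,2R)-3-methyl-5-(triisopropylsilyloxy)cyclohex-4-ene-1,2-diyl]dimethanol (C3 epimers)
Conditions: LiAlH4, Et2O, 0 °C; aq. NaOH work-up
Reagents that add atoms: none
Why: hydride reduction of both esters to the primary alcohols (future C11, C12); a TIPS enol ether should be inert to LiAlH4.

Step 4
Reactants: 5 [(1R,2R)-3-methyl-5-(triisopropylsilyloxy)cyclohex-4-ene-1,2-diyl]dimethanol
Product: 6 (1R,2R)-3-methyl-5-(triisopropylsilyloxy)-1,2-bis(triisopropylsilyloxymethyl)cyclohex-4-ene (C3 epimers)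
Conditions: TIPSCl (2.2 equiv), imidazole, DMF, rt
Reagents that add atoms: chlorotriisopropylsilane, CC(C)[Si](Cl)(C(C)C)C(C)C
Why: standard silylation of two primary alcohols; the TIPS ethers are chosen to survive ozone, Grignard reagents, heat, base and dilute acid.

Step 5
Reactants: 6 (1R,2R)-3-methyl-5-(triisopropylsilyloxy)-1,2-bis(triisopropylsilyloxymethyl)cyclohex-4-ene
Product: 8 (3R,4S)-5-methyl-6-oxo-3,4-bis(triisopropylsilyloxymethyl)hexanoic acid (C5 epimers), via triisopropylsilyl ester 7 (not isolated)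
Conditions: O3, CH2Cl2/MeOH, −78 °C; Me2S, −78 °C → rt; aqueous work-up at pH 5
Reagents that add atoms: ozone, O=[O+][O-]
Why: ozonolysis of the silyl enol ether double bond (C1=C6) unravels the temporary ring into a chain with differentiated ends, an aldehyde at C1 and, after hydrolysis of the silyl ester, an acid at C6.

Step 6
Reactants: 8 (3R,4S)-5-methyl-6-oxo-3,4-bis(triisopropylsilyloxymethyl)hexanoic acid
Product: 9 (3R,4S)-N-methoxy-N,5-dimethyl-6-oxo-3,4-bis(triisopropylsilyloxymethyl)hexanamide (C5 epimers)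
Conditions: MeNH(OMe)·HCl, EDC·HCl, 1-hydroxybenzotriazole (cat.), N-methylmorpholine, CH2Cl2, 0 °C → rt
Reagents that add atoms: N,O-dimethylhydroxylamine hydrochloride, CNOC.Cl
Why: carbodiimide amide coupling; the secondary hydroxylamine cannot condense irreversibly with the aldehyde.

Step 7
Reactants: 9 (3R,4S)-N-methoxy-N,5-dimethyl-6-oxo-3,4-bis(triisopropylsilyloxymethyl)hexanamide; 10 vinylmagnesium bromide (CH2=CHMgBr)
Product: 11 (3R,4S)-6-hydroxy-N-methoxy-N,5-dimethyl-3,4-bis(triisopropylsilyloxymethyl)oct-7-enamide (C5 and C6 epimers)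
Conditions: CH2=CHMgBr (1.2 equiv), THF, −78 °C; then H2O
Reagents that add atoms: none
Why: Grignard 1,2‑addition that should be chemoselective, since an aldehyde reacts at −78 °C while a Weinreb amide is nearly inert at that temperature.

Step 8
Reactants: 11 (3R,4S)-6-hydroxy-N-methoxy-N,5-dimethyl-3,4-bis(triisopropylsilyloxymethyl)oct-7-enamide
Product: 12 (3R,4S)-N-methoxy-N,5-dimethyl-6-oxo-3,4-bis(triisopropylsilyloxymethyl)oct-7-enamide (C5 epimers)
Conditions: Dess–Martin periodinane, CH2Cl2, 0 °C → rt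
Reagents that add atoms: none
Why: Dess–Martin oxidation of the allylic alcohol to the vinyl ketone under near‑neutral conditions.

Step 9
Reactants: 12 (3R,4S)-N-methoxy-N,5-dimethyl-6-oxo-3,4-bis(triisopropylsilyloxymethyl)oct-7-enamide
Product: 13 (3R,4S,5Z)-6-(tert-butyldimethylsilyloxy)-N-methoxy-N,5-dimethyl-3,4-bis(triisopropylsilyloxymethyl)octa-5,7-dienamide
Conditions: TBSOTf, Et3N, CH2Cl2, −78 → 0 °C
Reagents that add atoms: tert-butyldimethylsilyl trifluoromethanesulfonate, CC(C)(C)[Si](C)(C)OS(=O)(=O)C(F)(F)F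
Why: soft enolisation of the vinyl ketone at its only α‑hydrogen (C10), the amide being left alone; the (Z) geometry (O–Si cis to the branched C9, vinyl cis to methyl) is expected because it avoids allylic strain between the vinyl group and C9.

Step 10
Reactants: 13 (3R,4S,5Z)-6-(tert-butyldimethylsilyloxy)-N-methoxy-N,5-dimethyl-3,4-bis(triisopropylsilyloxymethyl)octa-5,7-dienamide; 14 2-methylprop-1-enylmagnesium bromide (Me2C=CHMgBr)
Product: 15 (6R,7S,8Z)-9-(tert-butyldimethylsilyloxy)-2,8-dimethyl-6,7-bis(triisopropylsilyloxymethyl)undeca-2,8,10-trien-4-one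
Conditions: Me2C=CHMgBr, THF, −78 → 0 °C; pH 7 buffer
Reagents that add atoms: none
Why: Weinreb ketone synthesis; the chelated tetrahedral adduct prevents over‑addition and the silyl enol ether is inert to the Grignard reagent, so the enone dienophile is unveiled last, when no other enolisable ketone is present.

Step 11
Reactants: 15 (6R,7S,8Z)-9-(tert-butyldimethylsilyloxy)-2,8-dimethyl-6,7-bis(triisopropylsilyloxymethyl)undeca-2,8,10-trien-4-one
Product: 16 1-(tert-butyldimethylsilyloxy)-11,12-bis(triisopropylsilyloxy)drim-1-en-6-one (5α-H, 8β-H, 9α-H, 10β-methyl)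
Conditions: PhMe (0.01 M), 2,6-di-tert-butyl-4-methylphenol (trace), base-washed sealed tube, 160 °C; then 1,8-diazabicyclo[5.4.0]undec-7-ene (0.3 equiv), 90 °C
Reagents that add atoms: none
Why: Concerted thermal [4+2] cycloaddition in which the silyloxy diene C10=C1–C2=C3 adds across the enone double bond C5=C4, C3 bonding to the gem‑dimethyl carbon C4 and C10 to C5; the closest known reaction type is the thermal intramolecular Diels–Alder reaction of 1,7,9-decatrien-3-ones carrying a 2‑silyloxy diene. Ring A closes as the new cyclohexene (silyl enol ether C1=C2) and ring B closes at the same time in the fused mode, because the four‑atom tether C6–C9 joins C5 to C10 and makes the bridged orientation, which the 2‑silyloxy group would prefer electronically, inaccessible. C10 is set by the diene face that is attacked, controlled by C9 and C8: the tether adopts a chair with both CH2OTIPS groups equatorial and C9–H eclipsing the C1–OSi bond (allylic 1,3‑strain), which places the methyl group anti to H‑9, and the (Z)-enol ether keeps the tether on the outside of the diene. C5 arises trans to the C10 methyl through the chair transition state with the ketone exo; because C5 is α to the C6 ketone, the amidine treatment converges any cis‑fused epimer to the trans‑decalone. The step needs periselectivity against ionic aldol‑ or Michael‑type closure of the silyl enol ether onto the enone and against [1,5]-hydrogen shift in the diene, which neutral, Lewis‑acid‑free conditions and a moderate temperature should secure. Each new bond joins one fully substituted carbon to a less substituted one (C4 to the CH2 terminus C3, C10 to the CH carbon C5), which is what should keep the formation of two quaternary centres feasible.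

Step 12
Reactants: 16 1-(tert-butyldimethylsilyloxy)-11,12-bis(triisopropylsilyloxy)drim-1-en-6-one
Product: 18 1-(tert-butyldimethylsilyloxy)-11,12-bis(triisopropylsilyloxy)drima-1,6-dien-6-yl trifluoromethanesulfonate, via potassium C6 enolate 17 (not isolated)
Conditions: KN(SiMe3)2, THF, −78 °C; PhNTf2, −78 → 0 °C
Reagents that add atoms: N-phenylbis(trifluoromethanesulfonimide), O=S(=O)(N(c1ccccc1)S(=O)(=O)C(F)(F)F)C(F)(F)F
Why: kinetic deprotonation should occur at the C7 methylene and not at the hindered ring‑fusion C5–H, and O‑triflation fixes the Δ6 enol triflate; the C1 silyl enol ether keeps the other carbonyl masked.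

Step 13
Reactants: 18 1-(tert-butyldimethylsilyloxy)-11,12-bis(triisopropylsilyloxy)drima-1,6-dien-6-yl trifluoromethanesulfonate
Product: 19 1-(tert-butyldimethylsilyloxy)-11,12-bis(triisopropylsilyloxy)drima-1,6-diene (5α-H, 8β-H, 9α-H)
Conditions: Pd(OAc)2 (5 mol %), PPh3 (10 mol %), HCO2H, Et3N, DMF, 60 °C
Reagents that add atoms: none
Why: palladium‑catalysed formate reduction of an enol triflate (oxidative addition, formate decarboxylation, reductive elimination) replaces the C6 oxygen by hydrogen and leaves the C6=C7 alkene.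

Step 14
Reactants: 19 1-(tert-butyldimethylsilyloxy)-11,12-bis(triisopropylsilyloxy)drima-1,6-diene
Product: 20 11,12-bis(triisopropylsilyloxy)drim-6-en-1-one (5α-H, 8β-H, 9α-H)
Conditions: 1 M aq. HCl, THF, 0 °C
Reagents that add atoms: none
Why: acid hydrolysis of the silyl enol ether to the C1 ketone; primary TIPS ethers and the isolated alkene should survive, and C10 is quaternary so nothing can epimerise.

Step 15
Reactants: 20 11,12-bis(triisopropylsilyloxy)drim-6-en-1-one
Product: 21 11,12-bis(triisopropylsilyloxy)drim-6-en-1β-ol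
Conditions: NaBH4, MeOH/THF, −20 → 0 °C
Reagents that add atoms: none
Why: hydride reduction with a small reagent; axial attack on the α‑face, anti to the C10 methyl and away from the C11 silyloxymethyl group, should give the equatorial 1β‑alcohol.

Step 16
Reactants: 21 11,12-bis(triisopropylsilyloxy)drim-6-en-1β-ol; 22 (E)-3-(4-methoxyphenyl)prop-2-enoyl chloride
Product: 23 11,12-bis(triisopropylsilyloxy)drim-6-en-1β-yl (E)-4-methoxycinnamate
Conditions: 4-(dimethylamino)pyridine, Et3N, CH2Cl2, 0 → 40 °C
Reagents that add atoms: none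
Why: nucleophile‑catalysed acylation of the hindered secondary alcohol with the acid chloride, with retention at C1 and at the (E) double bond.

Step 17
Reactants: 23 11,12-bis(triisopropylsilyloxy)drim-6-en-1β-yl (E)-4-methoxycinnamate
Product: 24 11,12-dihydroxydrim-6-en-1β-yl (E)-4-methoxycinnamate
Conditions: HF·pyridine, pyridine, THF, 0 °C → rt
Reagents that add atoms: none
Why: fluoride‑mediated cleavage of both primary silyl ethers under non‑basic conditions, which should avoid ester cleavage and acyl migration from O1 to the nearby C11 hydroxyl.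

Step 18
Reactants: 24 11,12-dihydroxydrim-6-en-1β-yl (E)-4-methoxycinnamate
Product: 25 6α,7α-epoxy-11,12-dihydroxydriman-1β-yl (E)-4-methoxycinnamate (8β-H)
Conditions: mCPBA, CH2Cl2, 0 °C; NaHCO3 wash
Reagents that add atoms: 3-chloroperoxybenzoic acid, O=C(OO)c1cccc(Cl)c1
Why: Prilezhaev epoxidation of the ring alkene from the α‑face, since the β‑face is blocked by the axial C10 and C4 methyl groups and the α‑oriented C12 hydroxyl can guide the peracid; the cinnamate double bond is electron‑poor and should not react.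

Step 19
Reactants: 25 6α,7α-epoxy-11,12-dihydroxydriman-1β-yl (E)-4-methoxycinnamate
Product: 27 6α-hydroxy-11,12-dioxodrim-7-en-1β-yl (E)-4-methoxycinnamate (the target), via epoxy dialdehyde 26 (not isolated)
Conditions: (COCl)2 (2.1 equiv), DMSO, CH2Cl2, −78 °C; Et3N, −78 → 0 °C
Reagents that add atoms: none
Why: Swern oxidation converts both primary alcohols at once (so no lactol can form), and the β,γ‑epoxy aldehyde then opens by E1cB elimination (C8 enolate expels the C7–O bond) to give the C7=C8 enal and the 6α‑hydroxyl with the configuration of the epoxide, while C9 should hold under triethylamine at or below 0 °C.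

**Compound list**

1 | (E)-pent-3-en-2-one | C/C=C/C(C)=O | starting material
2 | (E)-2-(triisopropylsilyloxy)penta-1,3-diene | C=C(O[Si](C(C)C)(C(C)C)C(C)C)/C=C/C | intermediate
3 | diethyl fumarate | CCOC(=O)/C=C/C(=O)OCC | starting material
4 | diethyl (1R,2R)-3-methyl-5-(triisopropylsilyloxy)cyclohex-4-ene-1,2-dicarboxylate (C3 epimers) | CCOC(=O)[C@H]1[C@H](C(=O)OCC)CC(O[Si](C(C)C)(C(C)C)C(C)C)=CC1C | intermediate
5 | [(1R,2R)-3-methyl-5-(triisopropylsilyloxy)cyclohex-4-ene-1,2-diyl]dimethanol (C3 epimers) | OC[C@H]1[C@H](CO)CC(O[Si](C(C)C)(C(C)C)C(C)C)=CC1C | intermediate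
6 | (1R,2R)-3-methyl-5-(triisopropylsilyloxy)-1,2-bis(triisopropylsilyloxymethyl)cyclohex-4-ene (C3 epimers) | CC(C)[Si](OC[C@H]1[C@H](CO[Si](C(C)C)(C(C)C)C(C)C)CC(O[Si](C(C)C)(C(C)C)C(C)C)=CC1C)(C(C)C)C(C)C | intermediate
7 | triisopropylsilyl (3R,4S)-5-methyl-6-oxo-3,4-bis(triisopropylsilyloxymethyl)hexanoate (C5 epimers) | O=CC(C)[C@@H](CO[Si](C(C)C)(C(C)C)C(C)C)[C@H](CO[Si](C(C)C)(C(C)C)C(C)C)CC(=O)O[Si](C(C)C)(C(C)C)C(C)C | intermediate
8 | (3R,4S)-5-methyl-6-oxo-3,4-bis(triisopropylsilyloxymethyl)hexanoic acid (C5 epimers) | O=CC(C)[C@@H](CO[Si](C(C)C)(C(C)C)C(C)C)[C@H](CO[Si](C(C)C)(C(C)C)C(C)C)CC(=O)O | intermediate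
9 | (3R,4S)-N-methoxy-N,5-dimethyl-6-oxo-3,4-bis(triisopropylsilyloxymethyl)hexanamide (C5 epimers) | O=CC(C)[C@@H](CO[Si](C(C)C)(C(C)C)C(C)C)[C@H](CO[Si](C(C)C)(C(C)C)C(C)C)CC(=O)N(C)OC | intermediate
10 | vinylmagnesium bromide (CH2=CHMgBr) | C=C[Mg]Br | starting material
11 | (3R,4S)-6-hydroxy-N-methoxy-N,5-dimethyl-3,4-bis(triisopropylsilyloxymethyl)oct-7-enamide (C5 and C6 epimers) | C=CC(O)C(C)[C@@H](CO[Si](C(C)C)(C(C)C)C(C)C)[C@H](CO[Si](C(C)C)(C(C)C)C(C)C)CC(=O)N(C)OC | intermediate
12 | (3R,4S)-N-methoxy-N,5-dimethyl-6-oxo-3,4-bis(triisopropylsilyloxymethyl)oct-7-enamide (C5 epimers) | C=CC(=O)C(C)[C@@H](CO[Si](C(C)C)(C(C)C)C(C)C)[C@H](CO[Si](C(C)C)(C(C)C)C(C)C)CC(=O)N(C)OC | intermediate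
13 | (3R,4S,5Z)-6-(tert-butyldimethylsilyloxy)-N-methoxy-N,5-dimethyl-3,4-bis(triisopropylsilyloxymethyl)octa-5,7-dienamide | C=C/C(O[Si](C)(C)C(C)(C)C)=C(\C)[C@@H](CO[Si](C(C)C)(C(C)C)C(C)C)[C@H](CO[Si](C(C)C)(C(C)C)C(C)C)CC(=O)N(C)OC | intermediate
14 | 2-methylprop-1-enylmagnesium bromide (Me2C=CHMgBr) | CC(C)=C[Mg]Br | starting material
15 | (6R,7S,8Z)-9-(tert-butyldimethylsilyloxy)-2,8-dimethyl-6,7-bis(triisopropylsilyloxymethyl)undeca-2,8,10-trien-4-one | C=C/C(O[Si](C)(C)C(C)(C)C)=C(\C)[C@@H](CO[Si](C(C)C)(C(C)C)C(C)C)[C@H](CO[Si](C(C)C)(C(C)C)C(C)C)CC(=O)C=C(C)C | intermediate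
16 | 1-(tert-butyldimethylsilyloxy)-11,12-bis(triisopropylsilyloxy)drim-1-en-6-one (5α-H, 8β-H, 9α-H, 10β-methyl) | CC(C)(C)[Si](C)(C)OC1=CCC(C)(C)[C@@H]2C(=O)C[C@@H](CO[Si](C(C)C)(C(C)C)C(C)C)[C@H](CO[Si](C(C)C)(C(C)C)C(C)C)[C@@]12C | intermediate
17 | potassium enolate of 16 (C6–O−, C6=C7) | CC(C)(C)[Si](C)(C)OC1=CCC(C)(C)[C@@H]2C([O-])=C[C@@H](CO[Si](C(C)C)(C(C)C)C(C)C)[C@H](CO[Si](C(C)C)(C(C)C)C(C)C)[C@@]12C.[K+] | intermediate
18 | 1-(tert-butyldimethylsilyloxy)-11,12-bis(triisopropylsilyloxy)drima-1,6-dien-6-yl trifluoromethanesulfonate | CC(C)(C)[Si](C)(C)OC1=CCC(C)(C)[C@@H]2C(OS(=O)(=O)C(F)(F)F)=C[C@@H](CO[Si](C(C)C)(C(C)C)C(C)C)[C@H](CO[Si](C(C)C)(C(C)C)C(C)C)[C@@]12C | intermediate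
19 | 1-(tert-butyldimethylsilyloxy)-11,12-bis(triisopropylsilyloxy)drima-1,6-diene (5α-H, 8β-H, 9α-H) | CC(C)(C)[Si](C)(C)OC1=CCC(C)(C)[C@@H]2C=C[C@@H](CO[Si](C(C)C)(C(C)C)C(C)C)[C@H](CO[Si](C(C)C)(C(C)C)C(C)C)[C@@]12C | intermediate
20 | 11,12-bis(triisopropylsilyloxy)drim-6-en-1-one (5α-H, 8β-H, 9α-H) | O=C1CCC(C)(C)[C@@H]2C=C[C@@H](CO[Si](C(C)C)(C(C)C)C(C)C)[C@H](CO[Si](C(C)C)(C(C)C)C(C)C)[C@@]12C | intermediate
21 | 11,12-bis(triisopropylsilyloxy)drim-6-en-1β-ol | O[C@@H]1CCC(C)(C)[C@@H]2C=C[C@@H](CO[Si](C(C)C)(C(C)C)C(C)C)[C@H](CO[Si](C(C)C)(C(C)C)C(C)C)[C@@]12C | intermediate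
22 | (E)-3-(4-methoxyphenyl)prop-2-enoyl chloride | COc1ccc(/C=C/C(Cl)=O)cc1 | starting material
23 | 11,12-bis(triisopropylsilyloxy)drim-6-en-1β-yl (E)-4-methoxycinnamate | COc1ccc(/C=C/C(=O)O[C@@H]2CCC(C)(C)[C@@H]3C=C[C@@H](CO[Si](C(C)C)(C(C)C)C(C)C)[C@H](CO[Si](C(C)C)(C(C)C)C(C)C)[C@@]23C)cc1 | intermediate
24 | 11,12-dihydroxydrim-6-en-1β-yl (E)-4-methoxycinnamate | COc1ccc(/C=C/C(=O)O[C@@H]2CCC(C)(C)[C@@H]3C=C[C@@H](CO)[C@H](CO)[C@@]23C)cc1 | intermediate
25 | 6α,7α-epoxy-11,12-dihydroxydriman-1β-yl (E)-4-methoxycinnamate (8β-H) | COc1ccc(/C=C/C(=O)O[C@@H]2CCC(C)(C)[C@@H]3[C@H]4O[C@H]4[C@@H](CO)[C@H](CO)[C@@]23C)cc1 | intermediate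
26 | 6α,7α-epoxy-11,12-dioxodriman-1β-yl (E)-4-methoxycinnamate (8β-H) | COc1ccc(/C=C/C(=O)O[C@@H]2CCC(C)(C)[C@@H]3[C@H]4O[C@H]4[C@@H](C=O)[C@H](C=O)[C@@]23C)cc1 | intermediate
27 | 6α-hydroxy-11,12-dioxodrim-7-en-1β-yl (E)-4-methoxycinnamate (CNP0283080.1) | COc1ccc(/C=C/C(=O)O[C@@H]2CCC(C)(C)[C@@H]3[C@@H](O)C=C(C=O)[C@H](C=O)[C@@]23C)cc1 | target

**Step count and risks**

Total: 19 steps. Longest linear sequence: 19 steps (1 → 27); compounds 3, 10, 14 and 22 enter as purchased reagents.

Steps most likely to fail: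

Step 11. The cycloaddition may be too slow, because a fully substituted diene terminus has to meet a β,β‑dimethyl enone; thermal [1,5]-hydrogen shift in the diene or ionic closure of the silyl enol ether onto the ketone could then take over.

Step 9. Soft enolisation may give poor control of the enol ether geometry, and the wrong isomer would place the tether on the inside of the diene. The fallback fixes the geometry by nucleophile addition to a ketene instead of by deprotonation. It sets out from 9: Pinnick oxidation (NaClO2, NaH2PO4, 2-methylbut-2-ene) gives the carboxylic acid F1. Oxalyl chloride with catalytic DMF gives the acid chloride F2. Et3N in Et2O at 0 °C eliminates HCl to the methyl(alkyl)ketene F3. Vinylmagnesium bromide 10 (THF, −78 °C) should attack the ketene carbonyl in the plane of its substituents from the side of the smaller methyl group, giving the magnesium (Z)-enolate F4 with the vinyl group cis to methyl. Trapping with TBSOTf returns to the route at 13.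

Step 15. Facial selectivity of hydride delivery to the C1 ketone may be poor, since both faces are hindered (three axial hydrogens on the α‑face, the C10 methyl and the C11 side chain on the β‑face). The fallback replaces substrate control by reagent control and makes no new compound (F0). It sets out from 20: Corey–Bakshi–Shibata reduction with (S)-1-methyl-3,3-diphenyltetrahydro-1H,3H-pyrrolo[1,2-c][1,3,2]oxazaborole (20 mol %) and catecholborane in toluene at −78 °C. The quaternary C10 is the large group and the C2 methylene the small one, so the catalyst should deliver hydride to give the (1R)-alcohol. This returns to the route at 21.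

Further compounds
F1 | step 9 | (3S,4R)-6-[methoxy(methyl)amino]-2-methyl-6-oxo-3,4-bis(triisopropylsilyloxymethyl)hexanoic acid (C2 epimers) | OC(=O)C(C)[C@@H](CO[Si](C(C)C)(C(C)C)C(C)C)[C@H](CO[Si](C(C)C)(C(C)C)C(C)C)CC(=O)N(C)OC
F2 | step 9 | acid chloride of F1 | ClC(=O)C(C)[C@@H](CO[Si](C(C)C)(C(C)C)C(C)C)[C@H](CO[Si](C(C)C)(C(C)C)C(C)C)CC(=O)N(C)OC
F3 | step 9 | ketene from F2 (C1=C10 cumulated with C1=O) | O=C=C(C)[C@@H](CO[Si](C(C)C)(C(C)C)C(C)C)[C@H](CO[Si](C(C)C)(C(C)C)C(C)C)CC(=O)N(C)OC
F4 | step 9 | bromomagnesium (Z)-dienolate corresponding to 13 | C=C/C(O[Mg]Br)=C(\C)[C@@H](CO[Si](C(C)C)(C(C)C)C(C)C)[C@H](CO[Si](C(C)C)(C(C)C)C(C)C)CC(=O)N(C)OC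
F0 | step 15 | none | none
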